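**Retrosynthetic overview**
1. The strategy rests on the furan ring of the benzofuran. Its C2=C3 double bond carries the methyl group on C3 and the tetrasubstituted benzene ring on C2, and this bond is formed last by a low-valent titanium ketone–ester coupling.
2. Cutting C2=C3 turns C3 and its methyl into the acetyl group of a 2-hydroxyacetophenone and C2 into the carboxyl carbon of a benzoic acid. O1 is the ester oxygen linking them, so an aryl ester is the cyclisation precursor.
3. Acid fragment 1 comes from 2,4,6-trihydroxybenzaldehyde. The prenyl group is installed by O-(1,1-dimethylpropargyl)ation, semihydrogenation and aromatic Claisen rearrangement to the one open ortho carbon, followed by O-methylation and aldehyde oxidation.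
4. Ketone fragment 2 is 2,4-dihydroxyacetophenone as its 4-MOM ether. The three phenols that are free in the target travel as MOM ethers and are released in the last step.
5. Ring order: both benzene rings are bought; the furan ring is the only ring built and is closed in step 9.

Key step: step 9

Remark on the chemistry: the target has no stereocentre and its side-chain alkene bears two identical methyl groups, so no configuration has to be controlled. The titanium diolate 13 is listed as its free diol.

Step 1
Reactants: 1 2,4,6-trihydroxybenzaldehyde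
Product: 2 2-hydroxy-4,6-bis(methoxymethoxy)benzaldehyde
Conditions: MOMCl (2.2 equiv), i-Pr2NEt (2.5 equiv), CH2Cl2, 0 °C to rt
Reagents that add atoms: chloromethyl methyl ether (MOMCl), COCCl
Why: Base-mediated O-alkylation (acetal formation) takes the 4-hydroxyl and one ortho hydroxyl, while the remaining ortho hydroxyl is held in a hydrogen bond to the aldehyde oxygen and should stay free with two equivalents of reagent.

Step 2
Reactants: 2 2-hydroxy-4,6-bis(methoxymethoxy)benzaldehyde; 3 3-chloro-3-methylbut-1-yne
Product: 4 4,6-bis(methoxymethoxy)-2-[(2-methylbut-3-yn-2-yl)oxy]benzaldehyde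
Conditions: 3 (1.5 equiv), DBU, CuCl2·2H2O (cat.), MeCN, 0 °C to rt
Reagents that add atoms: none
Why: Copper-catalysed propargylic etherification, in which a copper acetylide ionises the tertiary chloride and the DBU-generated phenoxide is captured at the tertiary carbon, gives an ether that a direct SN2 reaction could not form.

Step 3
Reactants: 4 4,6-bis(methoxymethoxy)-2-[(2-methylbut-3-yn-2-yl)oxy]benzaldehyde
Product: 5 4,6-bis(methoxymethoxy)-2-[(2-methylbut-3-en-2-yl)oxy]benzaldehyde
Conditions: H2 (1 atm), Pd on CaCO3 poisoned with Pb(OAc)2, quinoline, EtOAc, rt, stopped at one equivalent of H2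
Reagents that add atoms: none
Why: Lindlar semihydrogenation reduces the terminal alkyne to the alkene on the poisoned palladium surface and should leave the aldehyde, the aryl ethers and the MOM acetals untouched.

Step 4
Reactants: 5 4,6-bis(methoxymethoxy)-2-[(2-methylbut-3-en-2-yl)oxy]benzaldehyde
Product: 6 2-hydroxy-4,6-bis(methoxymethoxy)-3-(3-methylbut-2-en-1-yl)benzaldehyde
Conditions: PhNEt2, 140–150 °C, argon
Reagents that add atoms: none
Why: The aromatic Claisen rearrangement, a [3,3]-sigmatropic shift, delivers the allyl terminus to C3, the only ortho carbon bearing hydrogen, so the tertiary ether becomes the linear 3-methylbut-2-enyl group and tautomerisation restores the chelated phenol.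

Step 5
Reactants: 6 2-hydroxy-4,6-bis(methoxymethoxy)-3-(3-methylbut-2-en-1-yl)benzaldehyde
Product: 7 2-methoxy-4,6-bis(methoxymethoxy)-3-(3-methylbut-2-en-1-yl)benzaldehyde
Conditions: MeI, K2CO3, DMF, rt to 40 °C
Reagents that add atoms: iodomethane (MeI), CI
Why: Williamson O-methylation of the only free phenol should proceed cleanly in DMF, where the chelated hydroxyl is deprotonated by K2CO3, while aldehyde, MOM ethers and alkene are inert.

Step 6
Reactants: 7 2-methoxy-4,6-bis(methoxymethoxy)-3-(3-methylbut-2-en-1-yl)benzaldehyde
Product: 8 2-methoxy-4,6-bis(methoxymethoxy)-3-(3-methylbut-2-en-1-yl)benzoic acid (fragment 1)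
Conditions: NaClO2, NaH2PO4, 2-methylbut-2-ene (large excess), t-BuOH/H2O, 0 °C to rt; work-up at pH about 4
Reagents that add atoms: sodium chlorite, [Na+].[O-]Cl=O
Why: In the Pinnick oxidation chlorous acid converts the aldehyde selectively to the acid, the excess 2-methylbut-2-ene consumes the hypochlorous acid that would otherwise attack the prenyl alkene or the electron-rich ring, and the phosphate buffer is mild enough for the MOM ethers.

Step 7
Reactants: 9 2,4-dihydroxyacetophenone
Product: 10 1-[2-hydroxy-4-(methoxymethoxy)phenyl]ethan-1-one (fragment 2)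
Conditions: MOMCl (1.1 equiv), K2CO3, acetone, 0 °C to rt
Reagents that add atoms: chloromethyl methyl ether (MOMCl), COCCl
Why: Selective O-alkylation is expected at the 4-hydroxyl, the more acidic and unchelated phenol, because the 2-hydroxyl is tied up in a hydrogen bond to the acetyl oxygen.

Step 8
Reactants: 8 2-methoxy-4,6-bis(methoxymethoxy)-3-(3-methylbut-2-en-1-yl)benzoic acid; 10 1-[2-hydroxy-4-(methoxymethoxy)phenyl]ethan-1-one
Product: 12 2-acetyl-5-(methoxymethoxy)phenyl 2-methoxy-4,6-bis(methoxymethoxy)-3-(3-methylbut-2-en-1-yl)benzoate, via O-acylisourea 11 (not isolated)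
Conditions: DCC (1.3 equiv), DMAP (1 equiv), CH2Cl2, 0 °C to rt
Reagents that add atoms: none
Why: In this Steglich esterification DCC activates the hindered acid as O-acylisourea 11 and DMAP relays the acyl group to the weakly nucleophilic chelated phenol under neutral conditions, so no enolate forms and a Baker–Venkataraman acyl shift to the acetyl methyl is avoided.

Step 9
Reactants: 12 2-acetyl-5-(methoxymethoxy)phenyl 2-methoxy-4,6-bis(methoxymethoxy)-3-(3-methylbut-2-en-1-yl)benzoate
Product: 14 2-[2-methoxy-4,6-bis(methoxymethoxy)-3-(3-methylbut-2-en-1-yl)phenyl]-6-(methoxymethoxy)-3-methyl-1-benzofuran, via titanium 2,3-dihydrobenzofuran-2,3-diolate 13 (not isolated)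
Conditions: TiCl3, Zn dust, THF, reflux 2 h (pre-reduction); then 12 in THF by syringe pump over about 6 h at reflux, high dilution; aqueous K2CO3 work-up
Reagents that add atoms: none
Why: Zinc-reduced TiCl3 (low-valent titanium) transfers an electron to the aryl methyl ketone of 12, and the titanium-bound ketyl carbon adds to the ester carbonyl held ortho through the phenolic oxygen, giving the titanium diolate 13, whose two C–O bonds are then cleaved on the oxophilic metal to leave the C2=C3 double bond. The closest known reaction type is the McMurry-type intramolecular ketone–ester coupling of 2-acyloxyaryl ketones to 2,3-disubstituted benzofurans. The furan ring, the only ring formed, closes in a 5-exo-trig mode by attack of the ketyl carbon (future C3) on the exocyclic ester C=O (future C2), with O1 already in place. The two stereocentres of 13 arise without control and are both erased on deoxygenation, so the aromatic product carries none. The step needs chemoselectivity for intramolecular cross-coupling over intermolecular ketone–ketone pinacol coupling and over reductive cleavage of the aryl ester; the rigid ortho tether, slow addition at high dilution and the twisted, still electrophilic di-ortho-substituted aroyl carbonyl should secure it, and the regiochemistry (aryl on C2, methyl on C3) is fixed by the ester connectivity. The prenyl alkene and the aryl ethers should be inert, and pre-reduction of TiCl3 limits Lewis-acid loss of MOM groups, which would in any case only anticipate step 10.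

Step 10
Reactants: 14 2-[2-methoxy-4,6-bis(methoxymethoxy)-3-(3-methylbut-2-en-1-yl)phenyl]-6-(methoxymethoxy)-3-methyl-1-benzofuran
Product: 15 glycybenzofuran, 4-(6-hydroxy-3-methyl-1-benzofuran-2-yl)-5-methoxy-6-(3-methylbut-2-en-1-yl)benzene-1,3-diol
Conditions: HCl (about 1 M) in MeOH, 40 °C, short reaction time, NaHCO3 quench
Reagents that add atoms: none
Why: Acid-catalysed acetal solvolysis transfers the three methoxymethyl groups to methanol, and the low acid strength, moderate temperature and short time are chosen so that the prenyl alkene is not protonated and does not close onto the adjacent hydroxyl.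

**Compound list**
1 | 2,4,6-trihydroxybenzaldehyde | O=Cc1c(O)cc(O)cc1O | starting material
2 | 2-hydroxy-4,6-bis(methoxymethoxy)benzaldehyde | O=Cc1c(O)cc(OCOC)cc1OCOC | intermediate
3 | 3-chloro-3-methylbut-1-yne | C#CC(C)(C)Cl | starting material
4 | 4,6-bis(methoxymethoxy)-2-[(2-methylbut-3-yn-2-yl)oxy]benzaldehyde | O=Cc1c(OC(C)(C)C#C)cc(OCOC)cc1OCOC | intermediate
5 | 4,6-bis(methoxymethoxy)-2-[(2-methylbut-3-en-2-yl)oxy]benzaldehyde | O=Cc1c(OC(C)(C)C=C)cc(OCOC)cc1OCOC | intermediate
6 | 2-hydroxy-4,6-bis(methoxymethoxy)-3-(3-methylbut-2-en-1-yl)benzaldehyde | O=Cc1c(O)c(CC=C(C)C)c(OCOC)cc1OCOC | intermediate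
7 | 2-methoxy-4,6-bis(methoxymethoxy)-3-(3-methylbut-2-en-1-yl)benzaldehyde | COc1c(CC=C(C)C)c(OCOC)cc(OCOC)c1C=O | intermediate
8 | 2-methoxy-4,6-bis(methoxymethoxy)-3-(3-methylbut-2-en-1-yl)benzoic acid (fragment 1) | COc1c(CC=C(C)C)c(OCOC)cc(OCOC)c1C(=O)O | intermediate
9 | 2,4-dihydroxyacetophenone | CC(=O)c1ccc(O)cc1O | starting material
10 | 1-[2-hydroxy-4-(methoxymethoxy)phenyl]ethan-1-one (fragment 2) | CC(=O)c1ccc(OCOC)cc1O | intermediate
11 | N,N'-dicyclohexyl-O-[2-methoxy-4,6-bis(methoxymethoxy)-3-(3-methylbut-2-en-1-yl)benzoyl]isourea (formed in the flask, not isolated) | COc1c(CC=C(C)C)c(OCOC)cc(OCOC)c1C(=O)OC(=NC1CCCCC1)NC1CCCCC1 | intermediate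
12 | 2-acetyl-5-(methoxymethoxy)phenyl 2-methoxy-4,6-bis(methoxymethoxy)-3-(3-methylbut-2-en-1-yl)benzoate | COc1c(CC=C(C)C)c(OCOC)cc(OCOC)c1C(=O)Oc1cc(OCOC)ccc1C(C)=O | intermediate
13 | titanium-bound 2-[2-methoxy-4,6-bis(methoxymethoxy)-3-(3-methylbut-2-en-1-yl)phenyl]-6-(methoxymethoxy)-3-methyl-2,3-dihydro-1-benzofuran-2,3-diolate, drawn as the free diol, mixture of diastereomers (formed in the flask, not isolated) | COc1c(CC=C(C)C)c(OCOC)cc(OCOC)c1C1(O)Oc2cc(OCOC)ccc2C1(C)O | intermediate
14 | 2-[2-methoxy-4,6-bis(methoxymethoxy)-3-(3-methylbut-2-en-1-yl)phenyl]-6-(methoxymethoxy)-3-methyl-1-benzofuran (tris-MOM glycybenzofuran) | COc1c(CC=C(C)C)c(OCOC)cc(OCOC)c1-c1oc2cc(OCOC)ccc2c1C | intermediate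
15 | glycybenzofuran, 4-(6-hydroxy-3-methyl-1-benzofuran-2-yl)-5-methoxy-6-(3-methylbut-2-en-1-yl)benzene-1,3-diol | COc1c(CC=C(C)C)c(O)cc(O)c1-c1oc2cc(O)ccc2c1C | target

**Step count**
Total: 10 steps. Longest linear sequence: 9 steps (steps 1–6, 8, 9, 10); step 7 is the one-step branch to fragment 2.

**Steps most likely to fail**

Step 9 (key coupling). What may go wrong: intermolecular pinacol-type dimerisation of the ketone, reductive scission of the aryl ester C–O bond before ring closure, and Lewis-acid-promoted loss of MOM ethers leading to polar mixtures. The fallback replaces the reductive coupling by an intramolecular Wittig olefination of the ester carbonyl, which forms the same C2=C3 bond without low-valent metal. It sets out from keto ester 12. Luche reduction of the ketone (NaBH4, CeCl3·7H2O, MeOH/THF, −40 °C, cold acetic acid quench to hold back acyl migration) should give the racemic benzylic alcohol 2-(1-hydroxyethyl)-5-(methoxymethoxy)phenyl 2-methoxy-4,6-bis(methoxymethoxy)-3-(3-methylbut-2-en-1-yl)benzoate F1. Appel bromination (CBr4, PPh3, CH2Cl2, 0 °C) should convert it into the benzylic bromide 2-(1-bromoethyl)-5-(methoxymethoxy)phenyl 2-methoxy-4,6-bis(methoxymethoxy)-3-(3-methylbut-2-en-1-yl)benzoate F2. This is carried crude into PPh3 in MeCN at 60 °C to give the phosphonium salt {1-[2-(aroyloxy)-4-(methoxymethoxy)phenyl]ethyl}triphenylphosphonium bromide F3. Et3N in toluene at reflux then generates the ylide, which attacks the ester carbonyl and expels triphenylphosphine oxide, returning to the route at 14.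

Step 2 (tertiary propargyl ether). What may go wrong: slow O-alkylation of the hydrogen-bonded, sterically flanked phenoxide, so that the tertiary chloride is consumed by elimination of HCl or copper-mediated oligomerisation before the ether forms. The fallback is a Tsuji–Trost O-allylation that sets out from phenol 2. The reagent is tert-butyl 2-methylbut-3-en-2-yl carbonate F4, prepared from 2-methylbut-3-en-2-ol, n-BuLi and Boc2O. With catalytic Pd(PPh3)4, a zerovalent palladium complex, in THF at 0 °C, the phenoxide should attack the more substituted terminus of the allylpalladium intermediate under kinetic control. This gives the 1,1-dimethylallyl ether directly and returns to the route at 5, so that step 3 is no longer needed.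

Step 10 (global deprotection). What may go wrong: protonation of the prenyl double bond and capture of the tertiary cation by the neighbouring hydroxyl (chroman formation), or addition of methanol across the alkene, competing with acetal cleavage. The fallback avoids free Brønsted acid and sets out from 14. TMSOTf and 2,2'-bipyridyl in MeCN at 0 °C should exchange each aryl MOM ether for a silyl ether, giving 2-[2-methoxy-3-(3-methylbut-2-en-1-yl)-4,6-bis(trimethylsilyloxy)phenyl]-3-methyl-6-(trimethylsilyloxy)-1-benzofuran F5. Water during work-up (or K2CO3 in MeOH) hydrolyses it, and the route is rejoined at the target 15.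

**Further compounds**
F1 | step 9 | 2-(1-hydroxyethyl)-5-(methoxymethoxy)phenyl 2-methoxy-4,6-bis(methoxymethoxy)-3-(3-methylbut-2-en-1-yl)benzoate (racemic) | COc1c(CC=C(C)C)c(OCOC)cc(OCOC)c1C(=O)Oc1cc(OCOC)ccc1C(C)O
F2 | step 9 | 2-(1-bromoethyl)-5-(methoxymethoxy)phenyl 2-methoxy-4,6-bis(methoxymethoxy)-3-(3-methylbut-2-en-1-yl)benzoate (racemic) | COc1c(CC=C(C)C)c(OCOC)cc(OCOC)c1C(=O)Oc1cc(OCOC)ccc1C(C)Br
F3 | step 9 | {1-[2-(aroyloxy)-4-(methoxymethoxy)phenyl]ethyl}triphenylphosphonium bromide, aroyl = 2-methoxy-4,6-bis(methoxymethoxy)-3-(3-methylbut-2-en-1-yl)benzoyl (racemic) | COc1c(CC=C(C)C)c(OCOC)cc(OCOC)c1C(=O)Oc1cc(OCOC)ccc1C(C)[P+](c1ccccc1)(c1ccccc1)c1ccccc1.[Br-]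
F4 | step 2 | tert-butyl 2-methylbut-3-en-2-yl carbonate | C=CC(C)(C)OC(=O)OC(C)(C)C
F5 | step 10 | 2-[2-methoxy-3-(3-methylbut-2-en-1-yl)-4,6-bis(trimethylsilyloxy)phenyl]-3-methyl-6-(trimethylsilyloxy)-1-benzofuran | COc1c(CC=C(C)C)c(O[Si](C)(C)C)cc(O[Si](C)(C)C)c1-c1oc2cc(O[Si](C)(C)C)ccc2c1C
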